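The route rests on disconnecting the C3–C4 bond of the cyclohexanone ring (ring B). In the target, C4 is doubly benzylic and, through the C4a=C8a bond of the dimethoxybenzo ring A, vinylogously alpha to the C1 ketone, while C3 is the beta carbon of a C1–C2–C3 enone. Deprotonation of an achiral 2-benzylaryl tiglyl ketone therefore gives a 1-oxidohexatriene (C4=C4a–C8a=C1–C2=C3) whose 6π closure under a chiral potassium–crown ether base is planned to form the C3–C4 bond, ring B and the C3/C4 stereocentres in one operation; C2 follows by equilibration. The precursor comes from a benzylic Suzuki coupling and a Weinreb acylation; hydrogenolysis ends the route.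

Key step: step 4

Remark on numbering: naphthalen-1(2H)-one numbering of the target is used throughout; ring A is the dimethoxybenzo ring, ring B the cyclohexanone ring, ring C the pendant aryl ring.

Assumption: the sense of asymmetric induction of the chiral crown ether in step 4 cannot be predicted with certainty; the ligand antipode that leads to 12 is assigned by a test run.

Step 1
Reactants: 1 2-bromo-4,5-dimethoxybenzyl bromide; 2 [3-(benzyloxy)-4-methoxyphenyl]boronic acid
Product: 3 1-bromo-2-[3-(benzyloxy)-4-methoxybenzyl]-4,5-dimethoxybenzene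
Conditions: Pd(PPh3)4 (3 mol %), K2CO3, toluene/H2O, 70 °C
Reagents that add atoms: none
Why: Suzuki–Miyaura coupling at the benzylic C–Br bond, which adds to zerovalent palladium faster than the electron-rich aryl C–Br bond, should give the diarylmethane with the aryl bromide intact; no stereocenter is formed.

Step 2
Reactants: 4 tigloyl chloride ((E)-2-methylbut-2-enoyl chloride); 5 N,O-dimethylhydroxylamine hydrochloride
Product: 6 (E)-N-methoxy-N,2-dimethylbut-2-enamide
Conditions: K2CO3, CH2Cl2/H2O, 0 °C to rt
Reagents that add atoms: none
Why: Schotten–Baumann acylation of the hydroxylamine by the acid chloride should give the Weinreb amide with the E alkene untouched.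

Step 3
Reactants: 3 1-bromo-2-[3-(benzyloxy)-4-methoxybenzyl]-4,5-dimethoxybenzene; 6 (E)-N-methoxy-N,2-dimethylbut-2-enamide
Product: 9 (E)-1-{2-[3-(benzyloxy)-4-methoxybenzyl]-4,5-dimethoxyphenyl}-2-methylbut-2-en-1-one, via aryllithium 7 (not isolated), via lithium hemiaminal 8 (not isolated)
Conditions: n-BuLi, THF, −78 °C; then 6, −78 to 0 °C; then 1 M HCl
Reagents that add atoms: none
Why: Bromine–lithium exchange followed by the Weinreb ketone synthesis, in which the chelated tetrahedral adduct 8 resists a second addition and releases the enone only on acidic work-up, should place the tiglyl group ortho to the benzyl group with the E geometry retained.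

Step 4
Reactants: 9 (E)-1-{2-[3-(benzyloxy)-4-methoxybenzyl]-4,5-dimethoxyphenyl}-2-methylbut-2-en-1-one
Product: 12 (2S,3R,4R)-4-[3-(benzyloxy)-4-methoxyphenyl]-6,7-dimethoxy-2,3-dimethyl-3,4-dihydronaphthalen-1(2H)-one, via potassium trienolate 10 (not isolated), via potassium enolate 11 (not isolated)
Conditions: KN(SiMe3)2 (20 mol %), chiral bis(1,1′-binaphthyl-2,2′-diyl)-22-crown-6 (24 mol %, used as whichever enantiomer delivers 12), toluene (0.02 M), −40 to −20 °C; then MeOH, 0 °C; aq NH4Cl
Reagents that add atoms: none
Why: Proposed new method: the crown-bound potassium amide removes one proton of the C4 methylene of 9, which is diaryl-activated and vinylogously alpha to the C1 carbonyl through C4a=C8a, to give trienolate 10, whose C4 terminus adds to the enone beta carbon C3 in a 6-endo-trig Michael closure that is equally a thermal disrotatory 6π electrocyclization of the 1-oxidohexatriene C4=C4a–C8a=C1–C2=C3, forming the C3–C4 bond and ring B as enolate 11. The closest known reaction types are the chiral crown ether–potassium base catalysed asymmetric Michael additions of weakly acidic carbon acids and the oxyanion-driven ring expansion of 1-vinylbenzocyclobutenoxides to 1-tetralone enolates, which passes through the same kind of trienolate; an intramolecular enantioselective version on a diarylmethane has not been shown. The C3/C4 relation is fixed by the closure itself: with the ring C aryl group on C4 and the methyl group on C3 of the E-tiglyl unit both in the outside positions of the triene, disrotation places them cis. The absolute sense at C3 and C4 is to be set by the chiral potassium–crown cation that is ion-paired at the oxygen of 10 and shields one face of the helical triene. C2 is set last under thermodynamic control, since ketone 12 and enolate 11 exchange protons in the basic medium until the C2 methyl group sits trans to the C3 methyl group, both equatorial and free of a 1,3-diaxial clash with the axial C4 aryl group. The step needs reaction through the C4 carbanion although the gamma methyl group of the enone can also be deprotonated, which is secured because that deprotonation is reversible and leads back to 9, while low temperature and dilution hold back retro-Michael equilibration and intermolecular Michael addition.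

Step 5
Reactants: 12 (2S,3R,4R)-4-[3-(benzyloxy)-4-methoxyphenyl]-6,7-dimethoxy-2,3-dimethyl-3,4-dihydronaphthalen-1(2H)-one
Product: 13 (2S,3R,4R)-4-(3-hydroxy-4-methoxyphenyl)-6,7-dimethoxy-2,3-dimethyl-3,4-dihydronaphthalen-1(2H)-one
Conditions: H2 (1 atm), Pd/C (10%), EtOAc, rt
Reagents that add atoms: none
Why: Hydrogenolysis of the benzyl aryl ether on palladium should be faster than reduction of the hindered aryl ketone or cleavage at C4, and the neutral medium leaves the three stereocenters untouched.

Compound list
1 | 2-bromo-4,5-dimethoxybenzyl bromide | COc1cc(CBr)c(Br)cc1OC | starting material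
2 | [3-(benzyloxy)-4-methoxyphenyl]boronic acid | COc1ccc(B(O)O)cc1OCc1ccccc1 | starting material
3 | 1-bromo-2-[3-(benzyloxy)-4-methoxybenzyl]-4,5-dimethoxybenzene | COc1ccc(Cc2cc(OC)c(OC)cc2Br)cc1OCc1ccccc1 | intermediate
4 | tigloyl chloride, (E)-2-methylbut-2-enoyl chloride | C/C=C(\C)C(=O)Cl | starting material
5 | N,O-dimethylhydroxylamine hydrochloride | CNOC.Cl | starting material
6 | (E)-N-methoxy-N,2-dimethylbut-2-enamide | C/C=C(\C)C(=O)N(C)OC | intermediate
7 | {2-[3-(benzyloxy)-4-methoxybenzyl]-4,5-dimethoxyphenyl}lithium | COc1ccc(Cc2cc(OC)c(OC)cc2[Li])cc1OCc1ccccc1 | intermediate (not isolated)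
8 | lithium hemiaminal from 7 and 6, racemic at the new tetrahedral carbon | C/C=C(\C)C(O[Li])(N(C)OC)c1cc(OC)c(OC)cc1Cc1ccc(OC)c(OCc2ccccc2)c1 | intermediate (not isolated)
9 | (E)-1-{2-[3-(benzyloxy)-4-methoxybenzyl]-4,5-dimethoxyphenyl}-2-methylbut-2-en-1-one | C/C=C(\C)C(=O)c1cc(OC)c(OC)cc1Cc1ccc(OC)c(OCc2ccccc2)c1 | intermediate
10 | potassium trienolate of 9, drawn in its C4 carbanion form | C/C=C(\C)C(=O)c1cc(OC)c(OC)cc1[CH-]c1ccc(OC)c(OCc2ccccc2)c1.[K+] | intermediate (not isolated)
11 | potassium (3R,4R)-4-[3-(benzyloxy)-4-methoxyphenyl]-6,7-dimethoxy-2,3-dimethyl-3,4-dihydronaphthalen-1-olate | COc1ccc([C@@H]2c3cc(OC)c(OC)cc3C([O-])=C(C)[C@@H]2C)cc1OCc1ccccc1.[K+] | intermediate (not isolated)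
12 | (2S,3R,4R)-4-[3-(benzyloxy)-4-methoxyphenyl]-6,7-dimethoxy-2,3-dimethyl-3,4-dihydronaphthalen-1(2H)-one | COc1ccc([C@@H]2c3cc(OC)c(OC)cc3C(=O)[C@@H](C)[C@@H]2C)cc1OCc1ccccc1 | intermediate
13 | (2S,3R,4R)-4-(3-hydroxy-4-methoxyphenyl)-6,7-dimethoxy-2,3-dimethyl-3,4-dihydronaphthalen-1(2H)-one | COc1ccc([C@@H]2c3cc(OC)c(OC)cc3C(=O)[C@@H](C)[C@@H]2C)cc1O | target

Total step count: 5
Longest linear sequence: 4 (steps 1, 3, 4, 5)

Steps most likely to fail

Step 4 (Proposed new method). What may go wrong is poor facial discrimination by the chiral ion pair, so that the closure gives low enantiomeric excess, or slow turnover because the product enolate is a weaker base than the trienolate. The fallback sets out from 9 and comes back at 13. Compound 9 is cyclised without a chiral ligand (KOt-Bu, t-BuOH/THF, 0 °C), the known anionic Michael/6π closure of a ketone-activated benzylic carbanion, with the relative configuration argued in step 4. This should give 12 as a racemate, that is together with its enantiomer, the (2R,3S,4S)-benzyl ether F1. Hydrogenolysis as in step 5 gives 13 together with its enantiomer, the (2R,3S,4S)-phenol F2. The phenols are esterified with (1S)-(−)-camphanic chloride (Et3N, DMAP, CH2Cl2) to the diastereomeric esters, the camphanate of 13 F3 and the camphanate of the enantiomer F4, which are separated by crystallisation or chromatography. Methanolysis of F3 (K2CO3, MeOH, rt) returns 13.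

Step 3. What may go wrong is proton transfer from the acidic diarylmethane CH2 to the aryllithium, which would give the debrominated diarylmethane, or conjugate addition to the unsaturated amide. The fallback sets out from 3 and comes back at 9. Magnesium insertion (Mg, LiCl, THF) gives the less basic arylmagnesium bromide F5. Its 1,2-addition to (E)-2-methylbut-2-enal (THF, −20 °C, dilute HCl quench) gives the racemic allylic alcohol F6. Oxidation of this benzylic, allylic alcohol with MnO2 (CH2Cl2, rt) gives 9.

Step 1. What may go wrong is competing oxidative addition at the aryl C–Br bond, homocoupling to the bibenzyl, or solvolysis of the electron-rich benzylic bromide in the aqueous base. The fallback sets out from 2 and comes back at 3. Rhodium-catalysed 1,2-addition of boronic acid 2 to commercial 2-bromo-4,5-dimethoxybenzaldehyde ([RhCl(cod)]2, KOH, dioxane/H2O, 60 °C) gives the racemic diarylmethanol F7. Ionic deoxygenation of this doubly activated carbinol (Et3SiH, CF3CO2H, CH2Cl2, 0 °C) gives 3.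

Further compounds
F1 | step 4 | (2R,3S,4S)-4-[3-(benzyloxy)-4-methoxyphenyl]-6,7-dimethoxy-2,3-dimethyl-3,4-dihydronaphthalen-1(2H)-one, enantiomer of 12 | COc1ccc([C@H]2c3cc(OC)c(OC)cc3C(=O)[C@H](C)[C@H]2C)cc1OCc1ccccc1
F2 | step 4 | (2R,3S,4S)-4-(3-hydroxy-4-methoxyphenyl)-6,7-dimethoxy-2,3-dimethyl-3,4-dihydronaphthalen-1(2H)-one, enantiomer of 13 | COc1ccc([C@H]2c3cc(OC)c(OC)cc3C(=O)[C@H](C)[C@H]2C)cc1O
F3 | step 4 | (1S,4R)-camphanate ester of 13 | COc1ccc([C@@H]2c3cc(OC)c(OC)cc3C(=O)[C@@H](C)[C@@H]2C)cc1OC(=O)[C@@]12CC[C@@](C)(C(=O)O1)C2(C)C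
F4 | step 4 | (1S,4R)-camphanate ester of the enantiomer of 13 | COc1ccc([C@H]2c3cc(OC)c(OC)cc3C(=O)[C@H](C)[C@H]2C)cc1OC(=O)[C@@]12CC[C@@](C)(C(=O)O1)C2(C)C
F5 | step 3 | {2-[3-(benzyloxy)-4-methoxybenzyl]-4,5-dimethoxyphenyl}magnesium bromide | COc1ccc(Cc2cc(OC)c(OC)cc2[Mg]Br)cc1OCc1ccccc1
F6 | step 3 | (E)-1-{2-[3-(benzyloxy)-4-methoxybenzyl]-4,5-dimethoxyphenyl}-2-methylbut-2-en-1-ol, racemic | C/C=C(\C)C(O)c1cc(OC)c(OC)cc1Cc1ccc(OC)c(OCc2ccccc2)c1
F7 | step 1 | [3-(benzyloxy)-4-methoxyphenyl](2-bromo-4,5-dimethoxyphenyl)methanol, racemic | COc1ccc(C(O)c2cc(OC)c(OC)cc2Br)cc1OCc1ccccc1
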